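Kukoamine A ends in two identical secondary amides, N–C(=O)–CH2–CH2–aryl, each nitrogen on a (CH2)3 arm of the spermine chain and each aryl a catechol (benzene) ring. The route cuts both amides at the C(=O)–CH2 bond instead of the C–N bond: the carbonyl carbon arrives as an isocyanate carbon, the CH2CH2-aryl unit as a phenethyl Grignard reagent. In one operation two carbanions add to a linear diisocyanate, OCN–(CH2)3–N(Boc)–(CH2)4–N(Boc)–(CH2)3–NCO, forming both C–C bonds and both amides; no ring is closed. The diisocyanate comes from a double Curtius rearrangement of a diacid assembled from two pyrrolidin-2-one rings and 1,4-dibromobutane. Boron tribromide then unmasks everything.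

Key step: step 5

Assumption: the target has no stereogenic element (it is achiral), so nothing has to be set or preserved stereochemically; it is taken as the free base drawn, released from the hydrobromide formed in the last step.

Step 1
Reactants: 1 pyrrolidin-2-one (2.2 equiv); 2 1,4-dibromobutane
Product: 5 1,1'-(butane-1,4-diyl)di(pyrrolidin-2-one), via sodium 2-oxopyrrolidin-1-ide 3 (not isolated), via 1-(4-bromobutyl)pyrrolidin-2-one 4 (not isolated)
Conditions: NaH (2.3 equiv), THF, 0 °C → rt; then 2 (1.0 equiv), Bu4NI (cat.), reflux
Reagents that add atoms: none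
Why: The sodium lactamate is a soft N-nucleophile that should displace both primary bromides in two successive SN2 N-alkylations, the small excess of lactamate driving the second substitution to completion.

Step 2
Reactants: 5 1,1'-(butane-1,4-diyl)di(pyrrolidin-2-one)
Product: 7 4,4'-[butane-1,4-diylbis(tert-butoxycarbonylazanediyl)]dibutanoic acid, via bis(amino acid) dihydrochloride 6 (not isolated)
Conditions: 6 M HCl, reflux; evaporate; then NaOH (aq, pH 10–11), Boc2O (2.5 equiv), 1,4-dioxane, 0 °C → rt; then 1 M HCl to pH 3, 0 °C, EtOAc
Reagents that add atoms: water, O; di-tert-butyl dicarbonate, CC(C)(C)OC(=O)OC(=O)OC(C)(C)C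
Why: Acid-catalysed lactam hydrolysis should give the open-chain ammonium acid, which cannot re-close while protonated, and Boc2O then acylates the secondary amines in cold aqueous base (Schotten–Baumann-type carbamate formation) faster than they can re-lactamise.

Step 3
Reactants: 7 4,4'-[butane-1,4-diylbis(tert-butoxycarbonylazanediyl)]dibutanoic acid
Product: 10 di-tert-butyl butane-1,4-diylbis[(3-isocyanatopropyl)carbamate], via bis(ethyl carbonic) mixed anhydride 8 (not isolated), via bis(acyl azide) 9 (not isolated)
Conditions: ClCO2Et (2.2 equiv), Et3N (2.4 equiv), THF, −10 °C; NaN3 (3 equiv), H2O, 0 °C; extract into toluene, cold aq NaHCO3 wash, MgSO4 (never concentrated); then toluene, 80 °C until N2 evolution ends; concentrate under argon, use at once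
Reagents that add atoms: sodium azide, [Na+].[N-]=[N+]=[N-]
Why: Curtius rearrangement by the mixed-anhydride/azide protocol: azide should displace ethyl carbonate at the more electrophilic acyl carbonyl, and the dried acyl azide loses N2 at 80 °C with concerted migration of the CH2 group from carbon to nitrogen, the isocyanate persisting because the medium is aprotic and the carbamate nitrogens carry no hydrogen.

Step 4
Reactants: 11 4-(2-bromoethyl)-1,2-dimethoxybenzene
Product: 12 2-(3,4-dimethoxyphenyl)ethylmagnesium bromide (titrated THF solution)
Conditions: Mg turnings (1.5 equiv), I2 (cat.), THF, slow addition, 25–40 °C; titrate before use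
Reagents that add atoms: magnesium, [Mg]
Why: Oxidative insertion of magnesium into the primary C–Br bond (Grignard formation) should proceed normally, slow addition at moderate dilution holding back Wurtz coupling; the aryl methyl ethers are inert and the β-carbon carries no leaving group.

Step 5
Reactants: 10 di-tert-butyl butane-1,4-diylbis[(3-isocyanatopropyl)carbamate]; 12 2-(3,4-dimethoxyphenyl)ethylmagnesium bromide (two molecules per molecule of 10, 2.3 equiv used)
Product: 14 di-tert-butyl butane-1,4-diylbis({3-[3-(3,4-dimethoxyphenyl)propanamido]propyl}carbamate) (N5,N10-di-Boc tetra-O-methyl kukoamine A, spermine numbered as 1,5,10,14-tetraazatetradecane), via bis(bromomagnesium) amidate 13 (not isolated)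
Conditions: 12 added dropwise to 10, THF, −78 °C → −20 °C; sat. aq NH4Cl, −20 °C
Reagents that add atoms: none
Why: The sp3 carbanion of 12 adds to the central sp carbon of each N=C=O cumulene, with magnesium coordinating the heteroatoms, to give the bis(bromomagnesium) amidate 13, whose delocalised negative charge shuts down a second addition; aqueous NH4Cl then protonates it to the secondary amide. This is the long-established addition of Grignard reagents to isocyanates to give secondary amides, run here at both ends of one molecule. No ring is closed and no stereocentre is created, the product being achiral. The selectivity required is chemoselectivity for the two isocyanates over the two Boc carbamates: the heterocumulene carbon is far more electrophilic than a carbamate carbonyl flanked by two donor atoms, the carbamate nitrogens are fully substituted so no N–H quenches the reagent, and slow addition of 12 to 10 at −78 °C keeps the concentration of free Grignard reagent low. The absence of acidic hydrogen in 10 and of a β-leaving group in 12 leaves simple addition as the only accessible pathway, and the cold quench should keep the amidate nitrogen from closing onto the neighbouring Boc carbonyl.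

Step 6
Reactants: 14 N5,N10-di-Boc tetra-O-methyl kukoamine A
Product: 16 kukoamine A, via kukoamine A bis(hydrobromide) 15 (not isolated)
Conditions: BBr3 (12 equiv, 1 M in CH2Cl2), CH2Cl2, −78 °C → rt; MeOH, 0 °C, evaporate (×3); then degassed aq NH3, C18 (H2O → MeOH), Ar
Reagents that add atoms: none
Why: Boron tribromide coordinates each ether and carbamate oxygen, bromide removes the methyl groups by SN2 and the tert-butyl groups by ionisation (Lewis-acid aryl ether cleavage and Boc removal), the amides only form reversible adducts, methanolysis strips boron as volatile trimethyl borate with loss of CO2 from the carbamic acids, and ammonia frees the amines from the hydrobromide.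

Compound list
1 | pyrrolidin-2-one | O=C1CCCN1 | starting material
2 | 1,4-dibromobutane | BrCCCCBr | starting material
3 | sodium 2-oxopyrrolidin-1-ide | [Na+].O=C1CCC[N-]1 | intermediate (not isolated)
4 | 1-(4-bromobutyl)pyrrolidin-2-one | O=C1CCCN1CCCCBr | intermediate (not isolated)
5 | 1,1'-(butane-1,4-diyl)di(pyrrolidin-2-one) | O=C1CCCN1CCCCN1CCCC1=O | intermediate
6 | 4,4'-(butane-1,4-diyldiazanediyl)dibutanoic acid dihydrochloride | Cl.Cl.OC(=O)CCCNCCCCNCCCC(=O)O | intermediate (not isolated)
7 | 4,4'-[butane-1,4-diylbis(tert-butoxycarbonylazanediyl)]dibutanoic acid | OC(=O)CCCN(C(=O)OC(C)(C)C)CCCCN(C(=O)OC(C)(C)C)CCCC(=O)O | intermediate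
8 | bis(ethyl carbonic) mixed anhydride of 7 | CCOC(=O)OC(=O)CCCN(C(=O)OC(C)(C)C)CCCCN(C(=O)OC(C)(C)C)CCCC(=O)OC(=O)OCC | intermediate (not isolated)
9 | di-tert-butyl butane-1,4-diylbis[(4-azido-4-oxobutyl)carbamate] (bis(acyl azide)) | [N-]=[N+]=NC(=O)CCCN(C(=O)OC(C)(C)C)CCCCN(C(=O)OC(C)(C)C)CCCC(=O)N=[N+]=[N-] | intermediate (not isolated)
10 | di-tert-butyl butane-1,4-diylbis[(3-isocyanatopropyl)carbamate] | O=C=NCCCN(C(=O)OC(C)(C)C)CCCCN(C(=O)OC(C)(C)C)CCCN=C=O | intermediate
11 | 4-(2-bromoethyl)-1,2-dimethoxybenzene | BrCCc1ccc(OC)c(OC)c1 | starting material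
12 | 2-(3,4-dimethoxyphenyl)ethylmagnesium bromide | Br[Mg]CCc1ccc(OC)c(OC)c1 | intermediate
13 | bis(bromomagnesium) amidate of 14 (drawn N-bound) | COc1ccc(CCC(=O)N([Mg]Br)CCCN(C(=O)OC(C)(C)C)CCCCN(C(=O)OC(C)(C)C)CCCN([Mg]Br)C(=O)CCc2ccc(OC)c(OC)c2)cc1OC | intermediate (not isolated)
14 | di-tert-butyl butane-1,4-diylbis({3-[3-(3,4-dimethoxyphenyl)propanamido]propyl}carbamate) | O=C(CCc1ccc(OC)c(OC)c1)NCCCN(C(=O)OC(C)(C)C)CCCCN(C(=O)OC(C)(C)C)CCCNC(=O)CCc1ccc(OC)c(OC)c1 | intermediate
15 | kukoamine A bis(hydrobromide) | Br.Br.O=C(CCc1ccc(O)c(O)c1)NCCCNCCCCNCCCNC(=O)CCc1ccc(O)c(O)c1 | intermediate (not isolated)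
16 | kukoamine A, N,N'-[butane-1,4-diylbis(azanediylpropane-3,1-diyl)]bis[3-(3,4-dihydroxyphenyl)propanamide] | O=C(CCc1ccc(O)c(O)c1)NCCCNCCCCNCCCNC(=O)CCc1ccc(O)c(O)c1 | target

Total step count: 6. Longest linear sequence: 5 steps (steps 1, 2, 3, 5, 6); step 4 is a one-step branch that joins at step 5.

Steps most likely to fail

Step 5. The organomagnesium reagent may add to a Boc carbonyl, or the amidate may close onto the neighbouring carbamate. Addition may also stop at one end, with the remaining isocyanate lost to hydrolysis and urea cross-linking, or the reagent may lose titre through Wurtz coupling. The fallback gives up carbanion capture and forms the amides at the C–N bond. It sets out from 10, which is heated with benzyl alcohol (toluene, 80 °C, dibutyltin dilaurate cat.) to give N1,N14-bis(benzyloxycarbonyl)-N5,N10-bis(tert-butoxycarbonyl)spermine F1. Hydrogenolysis (H2, Pd/C, MeOH) then gives N5,N10-bis(tert-butoxycarbonyl)spermine F2. Commercial 3-(3,4-dimethoxyphenyl)propanoic acid is activated with EDC·HCl and HOBt (i-Pr2NEt, CH2Cl2) as 1H-benzotriazol-1-yl 3-(3,4-dimethoxyphenyl)propanoate F3, which acylates both primary amines of the diamine. The sequence comes back to the route at 14.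

Step 3. Activation may be incomplete at one of the two acids, azide may attack the carbonate carbonyl of the anhydride and return the acid, or traces of water may hydrolyse an isocyanate to an amine that captures a second isocyanate as urea oligomers. The fallback makes the acyl azide by nitrosation of an isolated, purifiable hydrazide instead of by displacement on a transient anhydride. It sets out from 7, which is esterified (MeI, K2CO3, DMF) to dimethyl 4,4'-[butane-1,4-diylbis(tert-butoxycarbonylazanediyl)]dibutanoate F4. Hydrazinolysis (N2H4·H2O, MeOH, reflux) gives di-tert-butyl butane-1,4-diylbis[(4-hydrazinyl-4-oxobutyl)carbamate] F5. Treatment with tert-butyl nitrite and HCl in dioxane/DMF at −20 °C (the peptide azide method, under which Boc groups survive) comes back to the route at the bis(acyl azide) 9, which is extracted into toluene and heated to 10 as in step 3.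

Step 6. tert-Butyl cations released under the strong Lewis acid may alkylate the electron-rich rings, ether cleavage may stop short of all four methyl groups, and the catechols may oxidise while the free base is released. The fallback stages the deprotection. It sets out from 14, which is treated with HCl (4 M in dioxane, rt) and worked up with aqueous NaOH/CH2Cl2 to give N1,N14-bis[3-(3,4-dimethoxyphenyl)propanoyl]spermine F6, a phenol-free amine that can be purified. Only then is BBr3 applied (CH2Cl2, −78 °C → rt; MeOH), coming back to the route at 15, which is neutralised to 16 as in step 6.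

Further compounds
F1 | step 5 | N1,N14-bis(benzyloxycarbonyl)-N5,N10-bis(tert-butoxycarbonyl)spermine | O=C(OCc1ccccc1)NCCCN(C(=O)OC(C)(C)C)CCCCN(C(=O)OC(C)(C)C)CCCNC(=O)OCc1ccccc1
F2 | step 5 | N5,N10-bis(tert-butoxycarbonyl)spermine, di-tert-butyl butane-1,4-diylbis[(3-aminopropyl)carbamate] | NCCCN(C(=O)OC(C)(C)C)CCCCN(C(=O)OC(C)(C)C)CCCN
F3 | step 5 | 1H-benzotriazol-1-yl 3-(3,4-dimethoxyphenyl)propanoate | COc1ccc(CCC(=O)On2nnc3ccccc23)cc1OC
F4 | step 3 | dimethyl 4,4'-[butane-1,4-diylbis(tert-butoxycarbonylazanediyl)]dibutanoate | COC(=O)CCCN(C(=O)OC(C)(C)C)CCCCN(C(=O)OC(C)(C)C)CCCC(=O)OC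
F5 | step 3 | di-tert-butyl butane-1,4-diylbis[(4-hydrazinyl-4-oxobutyl)carbamate] | NNC(=O)CCCN(C(=O)OC(C)(C)C)CCCCN(C(=O)OC(C)(C)C)CCCC(=O)NN
F6 | step 6 | N1,N14-bis[3-(3,4-dimethoxyphenyl)propanoyl]spermine (tetra-O-methylkukoamine A) | O=C(CCc1ccc(OC)c(OC)c1)NCCCNCCCCNCCCNC(=O)CCc1ccc(OC)c(OC)c1
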